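**Retrosynthetic overview**
- The target is traced back to a C10 ketone (methylenation), which comes from Wacker oxidation of a C9=C10 cycloheptene; the C6 hydroxyl comes from a C6 ketone, and the cinnamate is carried on O8 from the acyclic stage.
- The trans-fused hydroazulenone is disconnected by an intramolecular (4+3) cycloaddition: an epoxy enol silane (C5–C6–C7 oxyallyl unit; the epoxide oxygen becomes the C4 hydroxyl) adds to a tethered (1E,3E)-dienyl cinnamate (C8–C9–C10–C1). C1–C5 and C7–C8 form together, so both rings close in this one step, the cyclopentane bond leading and the cycloheptene bond following.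
- The feature that allows this: C6 is a carbinol flanked by C5 and C7 (a latent 2-oxyallyl unit), C4 carries oxygen next to C5, C8 carries oxygen at the end of the four-carbon arc C8–C9–C10–C1 of the seven-membered ring, and C2–C3–C4 of the five-membered ring serve as the tether.
- The acyclic precursor comes from an enal (cross-metathesis, then enol ester formation) and an epoxy ketone (Sharpless epoxide, isobutyl Grignard, oxidation), both built on (2E)-3-methylocta-2,7-dien-1-ol, made by carboalumination of hept-1-en-6-yne.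

Key step: step 9

Remark: atoms are numbered as in guaiane (C1–C15; isopropyl C11–C13 on C7); hept-1-en-6-yne, isobutylmagnesium bromide, crotonaldehyde and cinnamic anhydride are taken as purchased.

**Step 1**
Reactants: 1 hept-1-en-6-yne
Product: 4 (2E)-3-methylocta-2,7-dien-1-ol, via alkenyldimethylalane 2 (not isolated), via lithium alkenylalanate 3 (not isolated)
Conditions: Me3Al, Cp2ZrCl2 (cat.), CH2Cl2, 0 °C to rt; n-BuLi, THF, −78 °C; (CH2O)n, rt; aq. HCl
Reagents that add atoms: trimethylaluminium, C[Al](C)C; formaldehyde (from paraformaldehyde), C=O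
Why: Negishi carboalumination catalysed by Cp2ZrCl2 adds methyl and aluminium cis across the terminal alkyne, so hydroxymethylation of the derived alanate gives the E trisubstituted allylic alcohol, while the terminal alkene should stay inert.

**Step 2**
Reactants: 4 (2E)-3-methylocta-2,7-dien-1-ol
Product: 5 [(2S,3S)-3-methyl-3-(pent-4-en-1-yl)oxiran-2-yl]methanol
Conditions: Ti(OiPr)4 (cat.), L-(+)-diisopropyl tartrate, t-BuOOH, 4 Å molecular sieves, CH2Cl2, −20 °C
Reagents that add atoms: tert-butyl hydroperoxide, CC(C)(C)OO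
Why: Sharpless asymmetric epoxidation of the E allylic alcohol with the L-(+)-tartrate ligand should deliver oxygen to the face that gives the (2S,3S)-epoxide, which fixes C4 (S) and the C5 configuration that is inverted in step 9; the isolated terminal alkene does not react.

**Step 3**
Reactants: 5 [(2S,3S)-3-methyl-3-(pent-4-en-1-yl)oxiran-2-yl]methanol
Product: 6 (2R,3S)-3-methyl-3-(pent-4-en-1-yl)oxirane-2-carbaldehyde
Conditions: Dess–Martin periodinane, NaHCO3, CH2Cl2, 0 °C to rt
Reagents that add atoms: none
Why: Buffered Dess–Martin oxidation of the primary alcohol should give the epoxy aldehyde without epoxide opening or epimerisation.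

**Step 4**
Reactants: 6 (2R,3S)-3-methyl-3-(pent-4-en-1-yl)oxirane-2-carbaldehyde; 7 isobutylmagnesium bromide
Product: 8 3-methyl-1-[(2S,3S)-3-methyl-3-(pent-4-en-1-yl)oxiran-2-yl]butan-1-ol (both carbinol epimers)
Conditions: THF, −78 °C; then aq. NH4Cl
Reagents that add atoms: none
Why: Grignard addition to the aldehyde is much faster than attack on the trisubstituted epoxide at low temperature; the new carbinol centre forms as a mixture that is erased in step 5.

**Step 5**
Reactants: 8 3-methyl-1-[(2S,3S)-3-methyl-3-(pent-4-en-1-yl)oxiran-2-yl]butan-1-ol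
Product: 9 3-methyl-1-[(2R,3S)-3-methyl-3-(pent-4-en-1-yl)oxiran-2-yl]butan-1-one
Conditions: Dess–Martin periodinane, NaHCO3, CH2Cl2, rt
Reagents that add atoms: none
Why: Dess–Martin oxidation converges both carbinol epimers to the α,β-epoxy ketone; the epoxide stereocentres are not touched.

**Step 6**
Reactants: 9 3-methyl-1-[(2R,3S)-3-methyl-3-(pent-4-en-1-yl)oxiran-2-yl]butan-1-one; 10 (E)-crotonaldehyde
Product: 11 (2E)-6-[(2S,3R)-2-methyl-3-(3-methylbutanoyl)oxiran-2-yl]hex-2-enal
Conditions: second-generation Hoveyda–Grubbs catalyst, RuCl2(H2IMes)(=CH-C6H4-2-OiPr) (cat.), excess 10, CH2Cl2, 40 °C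
Reagents that add atoms: none
Why: Olefin cross-metathesis of the terminal alkene with excess crotonaldehyde should give the conjugated enal with E geometry under thermodynamic control; the epoxy ketone is inert to the catalyst.

**Step 7**
Reactants: 11 (2E)-6-[(2S,3R)-2-methyl-3-(3-methylbutanoyl)oxiran-2-yl]hex-2-enal; 12 (E,E)-cinnamic anhydride
Product: 13 (1E,3E)-6-[(2S,3R)-2-methyl-3-(3-methylbutanoyl)oxiran-2-yl]hexa-1,3-dien-1-yl (2E)-3-phenylprop-2-enoate
Conditions: Et3N, DMAP (cat.), MeCN, 60 °C
Reagents that add atoms: none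
Why: Soft enolisation (vinylogous enol ester formation): triethylamine reversibly removes the γ-hydrogen at C1 of the enal and the DMAP-activated anhydride O-acylates the dienolate, which should give the conjugated (1E,3E)-dienyl ester as the main isomer, while the far less acidic ketone stays untouched.

**Step 8**
Reactants: 13 (1E,3E)-6-[(2S,3R)-2-methyl-3-(3-methylbutanoyl)oxiran-2-yl]hexa-1,3-dien-1-yl (2E)-3-phenylprop-2-enoate
Product: 14 (1E,3E)-6-{(2S,3R)-2-methyl-3-[(1E)-3-methyl-1-(triethylsilyloxy)but-1-en-1-yl]oxiran-2-yl}hexa-1,3-dien-1-yl (2E)-3-phenylprop-2-enoate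
Conditions: lithium 2,2,6,6-tetramethylpiperidide (from the amine and n-BuLi), LiBr, Et3SiCl present from the start, THF, −78 °C
Reagents that add atoms: chlorotriethylsilane, CC[Si](Cl)(CC)CC
Why: Kinetic deprotonation at C7, the only readily enolisable position, by the hindered lithium amide through a closed (Ireland-type) transition state should give the E(O)-enolate, which is trapped in situ as the E silyl enol ether (isopropyl cis to C5); the cinnamate has no acidic hydrogen and the epoxide C–H is not removed.

**Step 9**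
Reactants: 14 (1E,3E)-6-{(2S,3R)-2-methyl-3-[(1E)-3-methyl-1-(triethylsilyloxy)but-1-en-1-yl]oxiran-2-yl}hexa-1,3-dien-1-yl (2E)-3-phenylprop-2-enoate
Product: 15 (1S,3aS,6R,7R,8aS)-1-methyl-8-oxo-7-(propan-2-yl)-1-(triethylsilyloxy)-1,2,3,3a,6,7,8,8a-octahydroazulen-6-yl (2E)-3-phenylprop-2-enoate
Conditions: Et3SiOTf (0.2 equiv), CH2Cl2, −78 °C, high dilution; then 2,6-lutidine, aq. NaHCO3
Reagents that add atoms: none
Why: Et3SiOTf silylates the epoxide oxygen; C5, which is allylic to the enol silane, is then attacked by the diene terminus C1 from the side opposite the leaving oxygen while the enol-ether carbon C7 bonds to C8 in the same asynchronous (4+3) event, and loss of the silyl group from the C6 oxygen to triflate returns the catalyst and unveils the ketone. The closest known reaction type is the silyl-triflate-catalysed (4+3) cycloaddition of epoxy enol silanes with dienes, inter- and intramolecular, which transfers the epoxide configuration with inversion. The cyclopentane closes by 5-exo attack of C1 on the allyl terminus C5 (endo with respect to the epoxide C–O bond, allowed by its allylic, loosened character), and the cycloheptene closes as the second σ-bond of the cycloaddition, C7 on C8, with a cis C9=C10 bond inherited from the s-cis diene. C5 is controlled by the (4S,5R) epoxide from step 2 (inversion, H5 cis to the C4 oxygen), C1 by the extended arrangement in which the C2–C3 tether joins the two outside positions and the silyloxy group points away from the diene (trans ring fusion), C8 by the E enol ester (cinnamate cis to C2), and C7 by the E enol silane (isopropyl inside, hence cis to the cinnamate). The step needs seven- rather than five-membered closure (C7 to C8, not to C10) and the extended rather than the compact array: the weakly donating acyloxy group avoids a long-lived cation after the first bond, the E,E diene reaches the s-cis form without inside substituents, and allylic strain with the cis isopropyl group keeps C4 outside on the allyl unit.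

**Step 10**
Reactants: 15 (1S,3aS,6R,7R,8aS)-1-methyl-8-oxo-7-(propan-2-yl)-1-(triethylsilyloxy)-1,2,3,3a,6,7,8,8a-octahydroazulen-6-yl (2E)-3-phenylprop-2-enoate
Product: 16 (1S,3aS,6R,7S,8R,8aR)-8-hydroxy-1-methyl-7-(propan-2-yl)-1-(triethylsilyloxy)-1,2,3,3a,6,7,8,8a-octahydroazulen-6-yl (2E)-3-phenylprop-2-enoate
Conditions: NaBH4, CeCl3·7H2O, MeOH, −40 °C
Reagents that add atoms: none
Why: Luche reduction: cerium-activated 1,2-hydride addition to the C6 ketone should occur from the α-face, opposite the isopropyl, cinnamate and silyloxy groups that all lie on the β-face, which sets the C6 hydroxyl β; the cinnamate double bond is not reduced.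

**Step 11**
Reactants: 16 (1S,3aS,6R,7S,8R,8aR)-8-hydroxy-1-methyl-7-(propan-2-yl)-1-(triethylsilyloxy)-1,2,3,3a,6,7,8,8a-octahydroazulen-6-yl (2E)-3-phenylprop-2-enoate
Product: 17 (1S,3aR,6R,7S,8R,8aR)-8-hydroxy-1-methyl-4-oxo-7-(propan-2-yl)-1-(triethylsilyloxy)decahydroazulen-6-yl (2E)-3-phenylprop-2-enoate
Conditions: PdCl2[2-(4,5-dihydro-1,3-oxazol-2-yl)quinoline] (cat.), AgSbF6 (cat.), aq. t-BuOOH, CH2Cl2, 0 °C to rt
Reagents that add atoms: tert-butyl hydroperoxide, CC(C)(C)OO
Why: Wacker-type oxidation of the internal cis-alkene by cationic divalent palladium and the hydroperoxide; the electron-withdrawing allylic ester should direct oxygen to the distal carbon C10, no stereocentre is created, and the transannular hemiketal with the C6 hydroxyl is disfavoured because it would be a trans-fused oxabicyclo[3.3.0]octane.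

**Step 12**
Reactants: 17 (1S,3aR,6R,7S,8R,8aR)-8-hydroxy-1-methyl-4-oxo-7-(propan-2-yl)-1-(triethylsilyloxy)decahydroazulen-6-yl (2E)-3-phenylprop-2-enoate
Product: 18 (1S,3aR,6R,7S,8R,8aR)-8-hydroxy-1-methyl-4-methylidene-7-(propan-2-yl)-1-(triethylsilyloxy)decahydroazulen-6-yl (2E)-3-phenylprop-2-enoate
Conditions: Zn, CH2Br2, TiCl4, THF/CH2Cl2, 0 °C to rt
Reagents that add atoms: dibromomethane, BrCBr
Why: Takai–Lombardo methylenation with the non-basic zinc/titanium methylene reagent should convert the C10 ketone into the exocyclic alkene without β-elimination of the cinnamate or epimerisation at C1, and it leaves the ester alone.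

**Step 13**
Reactants: 18 (1S,3aR,6R,7S,8R,8aR)-8-hydroxy-1-methyl-4-methylidene-7-(propan-2-yl)-1-(triethylsilyloxy)decahydroazulen-6-yl (2E)-3-phenylprop-2-enoate
Product: 19 (1S,3aR,6R,7S,8R,8aR)-1,8-dihydroxy-1-methyl-4-methylidene-7-(propan-2-yl)decahydroazulen-6-yl (2E)-3-phenylprop-2-enoate (CNP0290378.1)
Conditions: HF·pyridine, pyridine/THF, 0 °C to rt
Reagents that add atoms: none
Why: Fluoride-mediated cleavage of the tertiary triethylsilyl ether (desilylation), to which the ester, the alkenes and the alcohols are inert, frees the C4 hydroxyl.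

**Compound list**
1 | hept-1-en-6-yne | C#CCCCC=C | starting material
2 | [(1E)-2-methylhepta-1,6-dien-1-yl]dimethylalane | C[Al](C)/C=C(\C)CCCC=C | intermediate (not isolated)
3 | lithium butyl(dimethyl)[(1E)-2-methylhepta-1,6-dien-1-yl]alanate | [Li+].CCCC[Al-](C)(C)/C=C(\C)CCCC=C | intermediate (not isolated)
4 | (2E)-3-methylocta-2,7-dien-1-ol | OC/C=C(\C)CCCC=C | intermediate
5 | [(2S,3S)-3-methyl-3-(pent-4-en-1-yl)oxiran-2-yl]methanol | OC[C@@H]1O[C@@]1(C)CCCC=C | intermediate
6 | (2R,3S)-3-methyl-3-(pent-4-en-1-yl)oxirane-2-carbaldehyde | O=C[C@@H]1O[C@@]1(C)CCCC=C | intermediate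
7 | isobutylmagnesium bromide | CC(C)C[Mg]Br | starting material
8 | 3-methyl-1-[(2S,3S)-3-methyl-3-(pent-4-en-1-yl)oxiran-2-yl]butan-1-ol (carbinol epimers) | CC(C)CC(O)[C@@H]1O[C@@]1(C)CCCC=C | intermediate
9 | 3-methyl-1-[(2R,3S)-3-methyl-3-(pent-4-en-1-yl)oxiran-2-yl]butan-1-one | CC(C)CC(=O)[C@@H]1O[C@@]1(C)CCCC=C | intermediate
10 | (E)-crotonaldehyde | C/C=C/C=O | starting material
11 | (2E)-6-[(2S,3R)-2-methyl-3-(3-methylbutanoyl)oxiran-2-yl]hex-2-enal | CC(C)CC(=O)[C@@H]1O[C@@]1(C)CCC/C=C/C=O | intermediate
12 | (E,E)-cinnamic anhydride | O=C(/C=C/c1ccccc1)OC(=O)/C=C/c1ccccc1 | starting material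
13 | (1E,3E)-6-[(2S,3R)-2-methyl-3-(3-methylbutanoyl)oxiran-2-yl]hexa-1,3-dien-1-yl (2E)-3-phenylprop-2-enoate | CC(C)CC(=O)[C@@H]1O[C@@]1(C)CC/C=C/C=C/OC(=O)/C=C/c2ccccc2 | intermediate
14 | (1E,3E)-6-{(2S,3R)-2-methyl-3-[(1E)-3-methyl-1-(triethylsilyloxy)but-1-en-1-yl]oxiran-2-yl}hexa-1,3-dien-1-yl (2E)-3-phenylprop-2-enoate | CC(C)/C=C(/O[Si](CC)(CC)CC)[C@@H]1O[C@@]1(C)CC/C=C/C=C/OC(=O)/C=C/c2ccccc2 | intermediate
15 | (1S,3aS,6R,7R,8aS)-1-methyl-8-oxo-7-(propan-2-yl)-1-(triethylsilyloxy)-1,2,3,3a,6,7,8,8a-octahydroazulen-6-yl (2E)-3-phenylprop-2-enoate | C1=C[C@@H](OC(=O)/C=C/c3ccccc3)[C@@H](C(C)C)C(=O)[C@H]2[C@H]1CC[C@]2(C)O[Si](CC)(CC)CC | intermediate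
16 | (1S,3aS,6R,7S,8R,8aR)-8-hydroxy-1-methyl-7-(propan-2-yl)-1-(triethylsilyloxy)-1,2,3,3a,6,7,8,8a-octahydroazulen-6-yl (2E)-3-phenylprop-2-enoate | C1=C[C@@H](OC(=O)/C=C/c3ccccc3)[C@@H](C(C)C)[C@@H](O)[C@H]2[C@H]1CC[C@]2(C)O[Si](CC)(CC)CC | intermediate
17 | (1S,3aR,6R,7S,8R,8aR)-8-hydroxy-1-methyl-4-oxo-7-(propan-2-yl)-1-(triethylsilyloxy)decahydroazulen-6-yl (2E)-3-phenylprop-2-enoate | O=C1C[C@@H](OC(=O)/C=C/c3ccccc3)[C@@H](C(C)C)[C@@H](O)[C@H]2[C@H]1CC[C@]2(C)O[Si](CC)(CC)CC | intermediate
18 | (1S,3aR,6R,7S,8R,8aR)-8-hydroxy-1-methyl-4-methylidene-7-(propan-2-yl)-1-(triethylsilyloxy)decahydroazulen-6-yl (2E)-3-phenylprop-2-enoate | C=C1C[C@@H](OC(=O)/C=C/c3ccccc3)[C@@H](C(C)C)[C@@H](O)[C@H]2[C@H]1CC[C@]2(C)O[Si](CC)(CC)CC | intermediate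
19 | (1S,3aR,6R,7S,8R,8aR)-1,8-dihydroxy-1-methyl-4-methylidene-7-(propan-2-yl)decahydroazulen-6-yl (2E)-3-phenylprop-2-enoate | C=C1C[C@@H](OC(=O)/C=C/c2ccccc2)[C@@H](C(C)C)[C@@H](O)[C@H]2[C@H]1CC[C@]2(C)O | target

Total step count: 13. Longest linear sequence: 13 steps (1 to 19).

**Steps most likely to fail**

Step 9. The second bond may form at C10 instead of C8 (five-membered closure, a formal (3+2) outcome), the compact array may compete and give the cis ring fusion, or the C7 configuration may leak if the enol silane from step 8 is not isomerically pure or reacts stepwise.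

Step 11. Oxidation of the hindered cis-cycloalkene may be slow, water may attack at C9, or the free C6 hydroxyl may take part in the palladium-activated alkene. The fallback sets out from 16 and replaces the direct ketone synthesis by hydration and oxidation. Oxymercuration–demercuration (Hg(OCOCF3)2, THF/H2O; then NaBH4), which also places oxygen distal to the allylic ester, should give the 4,8-diol F1. Selective Dess–Martin oxidation of the new, less hindered C10 carbinol (the C6 hydroxyl is flanked by C5 and the isopropyl-bearing C7) comes back to the route at 17.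

Step 7. γ-Deprotonation under soft conditions may be incomplete, the enol ester may form as a 1E/1Z mixture, and the epoxy ketone may suffer on prolonged heating with amine. The fallback sets out from 8 and forms the dienyl ester from a kinetic potassium dienolate on a ketone-free intermediate. The alcohol is silylated (Et3SiCl, imidazole) to the silyl ether F2. Cross-metathesis with 10 under the conditions of step 6 gives the enal F3. KOt-Bu in THF at −78 °C followed by cinnamoyl chloride O-acylates the dienolate to the dienyl cinnamate F4. Buffered fluoride (Bu4NF/AcOH) frees the alcohol F5, and Dess–Martin oxidation comes back to the route at 13.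

**Further compounds**
F1 | step 11 | (1S,3aR,6R,7S,8R,8aR)-4,8-dihydroxy-1-methyl-7-(propan-2-yl)-1-(triethylsilyloxy)decahydroazulen-6-yl (2E)-3-phenylprop-2-enoate (C4 carbinol configuration open) | OC1C[C@@H](OC(=O)/C=C/c3ccccc3)[C@@H](C(C)C)[C@@H](O)[C@H]2[C@H]1CC[C@]2(C)O[Si](CC)(CC)CC
F2 | step 7 | triethyl{3-methyl-1-[(2S,3S)-3-methyl-3-(pent-4-en-1-yl)oxiran-2-yl]butoxy}silane (carbinol epimers) | CC(C)CC(O[Si](CC)(CC)CC)[C@@H]1O[C@@]1(C)CCCC=C
F3 | step 7 | (2E)-6-{(2S,3S)-2-methyl-3-[3-methyl-1-(triethylsilyloxy)butyl]oxiran-2-yl}hex-2-enal | CC(C)CC(O[Si](CC)(CC)CC)[C@@H]1O[C@@]1(C)CCC/C=C/C=O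
F4 | step 7 | (1E,3E)-6-{(2S,3S)-2-methyl-3-[3-methyl-1-(triethylsilyloxy)butyl]oxiran-2-yl}hexa-1,3-dien-1-yl (2E)-3-phenylprop-2-enoate | CC(C)CC(O[Si](CC)(CC)CC)[C@@H]1O[C@@]1(C)CC/C=C/C=C/OC(=O)/C=C/c2ccccc2
F5 | step 7 | (1E,3E)-6-[(2S,3S)-3-(1-hydroxy-3-methylbutyl)-2-methyloxiran-2-yl]hexa-1,3-dien-1-yl (2E)-3-phenylprop-2-enoate | CC(C)CC(O)[C@@H]1O[C@@]1(C)CC/C=C/C=C/OC(=O)/C=C/c2ccccc2
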